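## Structural features

Compound 21 is a single oxolane ring (O1, C2, C3, C4, C5) with three adjacent substituted carbons: C2 carries ring A (3,4,5-trimethoxyphenyl), C3 carries the hydroxymethyl carbon C3a, and C4 carries the methylene C4a that leads to ring B (4-hydroxy-3-methoxyphenyl); C5 is an unsubstituted OCH2. The stereocentres C2, C3 and C4 are contiguous, (2R,3S,4S): ring A is trans to C3a, and C3a is cis to C4a. The C2–O1 bond is a benzylic ether of an electron-rich arene: acid ionises it, which can invert C2 and exposes the cation to ring B (aryltetralin formation), and hydrogenolysis can cut it; the guaiacol phenol of ring B is oxidation-prone and must be masked. The 2,3-trans relation is the stable one and can be reached by equilibration, but the 3,4-cis relation between two carbon substituents is the less stable one and, together with the absolute configuration, is the real difficulty. The key step uses two features: the cis carbons C3a and C4a can be joined as a γ-lactone C3a(=O)–O–C4a (the extra oxygen sitting on the benzylic carbon of ring B), and the C2–H bond of a ring A benzyl ether hung from C5 through O1 is both α to oxygen and benzylic. A carbene at C3 of this lactone lies beside that C–H bond, so C2–C3 and the oxolane ring form by insertion while the ring fusion dictates 3,4-cis. The para-hydroxyl of ring B later allows the extra O–C4a bond to be cut without touching C2–O1.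

## Logic of the disconnections

21 to 20: no skeletal bond is removed; C2–O1 is treated as reversibly broken, so 21 is traced to its C2 epimer 20. The cut is placed here because 2,3-trans is the thermodynamic arrangement of the monocycle, which frees the ring-forming step from having to deliver it. The forward step must ionise C2–O1 and let the C5 hydroxyl reclose faster than ring B attacks the cation.

20 to 19 to 16: C3a is taken back to the carboxyl level (19), then the C4a–H bond is exchanged for a C4a–O bond to that carboxyl, with the ring B phenol silylated (16). The lactone locks C3a and C4a cis and is the template of the key step. The forward step must cleave one of two benzylic C–O bonds selectively; only ring B has a para oxygen, so a quinone methide can form only at C4a, and hydride must capture it before it tautomerises.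

16 to 15: the C2–C3 bond is cut and the oxolane ring opened, C3 becoming a diazo carbon. One ring, one C–C bond and two stereocentres are removed, leaving a monocyclic lactone with two centres. The forward step needs a carbene that selects the C2–H bond over all other reaction channels.

15 to 13: the C3=N2 bond is removed. This leaves a plain lactone; the forward step must activate C3 for diazo transfer without disturbing C4.

13 to 10 and 12, 12 to 11: the O1–C2 ether bond is cut. This separates ring A as a benzyl donor from a hydroxymethyl lactone. The forward etherification must avoid alkoxide formation, since the alkoxide of 10 can translactonise.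

10 to 9 to 7: C5 is taken back to the carboxyl level and then to an imide that carries the chiral controller. The forward steps must reduce an acid beside a lactone and cleave the imide without epimerising C4.

7 to 5 and 2 (through 6): the C4–C4a bond (aldol) and the lactone O–C3a bond are cut. Two simple pieces result, and the absolute configuration now comes from a recoverable auxiliary. The forward step must enolise the imide rather than the ester and give the syn adduct on one face.

5 to 3 and 4, 2 to 1: the N–acyl bond and the O–Si bond are cut, which reaches purchasable materials; the forward steps are routine acylation and silylation.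

## Other disconnections considered

Alternative 1: The cut removes O1–C2, C3–C4 and the C4a–ring B bond at once. In the forward key step the lithium alkoxide of prop-2-yn-1-ol A4 adds to the benzylidene malonate A2 (oxa-Michael, O1–C2). The malonate anion then attacks the alkyne held by the arylpalladium iodide (divalent palladium) that forms from the aryl iodide A3 and a zerovalent palladium catalyst such as Pd(PPh3)4 (C3–C4, ring closure). Reductive elimination joins C4a to ring B and gives the oxolane diester A1.
- In favour: maximal convergence. The whole skeleton and the ring come from three simple components in one operation, with about four steps to follow (loss of one ester, alkene hydrogenation, ester reduction, debenzylation). On step count this is clearly better than the chosen plan.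
- Against: C2 is created with nothing to direct its absolute sense, so A1 would be racemic and a single enantiomer would need a resolution or an unproven asymmetric variant. C4 would come from hydrogenation of the exocyclic alkene, where the face anti to the C3 ester is the face syn to ring A, so 3,4-cis is not assured. The same hydrogenation and the debenzylation endanger the benzylic C2–O1 bond.
- Comparison: both plans rely on thermodynamics for 2,3-trans (equal). The alternative leaves all three centres to later substrate control, whereas the chosen plan fixes C4 by an auxiliary and C3 by ring fusion. Both pass through a transition-metal intermediate; the palladium cascade is additionally exposed to retro-Michael loss of the alkoxide. The alternative wins on step economy, the chosen plan on security for one enantiomer.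

Alternative 2: The cut is C4–C5, with C5 supplied as the methylene of a methoxymethyl ether on O1. In the forward key step SnBr4 ionises the acetal of the alkyne A6 to the O1=C5 oxocarbenium ion. C4 of the aryl alkyne attacks C5 to close the ring, and bromide caps the vinyl cation at C4a (stabilised by ring B), giving the vinyl bromide A5.
- In favour: C2 and C3 are already in place and trans in the open-chain precursor, so no late correction of C2 is needed. On this point the alternative is better than the chosen plan. C5 comes from a one-carbon acetal, and the regiochemistry follows from cation stability.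
- Against: A6 needs two adjacent stereocentres set enantioselectively before the key step, and three protecting groups. SnBr4 is a strong Lewis acid on a substrate whose ring A benzylic C–O bond can ionise. C4 is again left to hydrogenation of an exocyclic alkene together with C–Br removal, with the same facial conflict and the same threat to C2–O1.
- Comparison: each key step forms one ring bond and one ring (equal). The chosen lactone template secures 3,4-cis in the ring-forming event itself; the alternative does not. Step counts should be comparable.

Alternative 3: The cut is O1–C2, with a temporary C2–C4 bond added as a cyclopropane. In the forward key step Sc(OTf)3 activates the formyl group of the cyclopropane carbaldehyde A8. The C2–C4 bond breaks with positive charge building at benzylic C2, and the formyl oxygen closes onto C2 (Cloke–Wilson-type ring expansion), giving the 2,3-dihydrofuran A7 with a C4=C5 enol ether.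
- In favour: the ring expansion is stereoconvergent at C2 and should close trans to the C3 substituent, so 2,3-trans arises directly (better than the chosen plan at C2). The endocyclic enol ether can be hydrogenated anti to the C3 substituent, which points to 3,4-cis. The key step is catalytic and redox-neutral.
- Against: A8 is a crowded cyclopropane with a quaternary carbon, and making it enantiopure at C3 needs an asymmetric cyclopropanation of a trisubstituted alkene or a resolution. Ring A is only a moderate donor (its para methoxy is twisted), so opening may need conditions that the acid-labile enol ether A7 and the aryl silyl ether tolerate poorly. Ring A on C2 opposes the desired hydrogenation face.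
- Comparison: both plans close the ring by a catalysed reorganisation of a small template and need a reduction afterwards (equal). The alternative is better at C2, weaker at C4 and in access to its precursor. Step counts should be about equal.

Key step: step 9

Remarks on the chemistry:
- Atom labels O1, C2–C5, C3a and C4a are those of the oxolane of 21 and are used for the same atoms in every intermediate; systematic names use their own locants.
- A convex-face argument concerns product stability, not the insertion transition state; the kinetic isomer of the insertion is taken to be ring A endo, 16 is numbered as that isomer, and C2 is set right in step 12.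
- The ring B phenol is carried as the triisopropylsilyl ether, which withstands LiOH/H2O2 and amide bases better than a tert-butyldimethylsilyl ether and still falls to fluoride; methyl 4-chloro-4-oxobutanoate is bought, which saves the opening and activation of the anhydride.

## Route

Step 1
Reactants: 1 vanillin (4-hydroxy-3-methoxybenzaldehyde)
Product: 2 3-methoxy-4-[(triisopropylsilyl)oxy]benzaldehyde
Conditions: i-Pr3SiCl, imidazole, DMF, 0 °C to rt
Reagents that add atoms: triisopropylsilyl chloride, CC(C)[Si](Cl)(C(C)C)C(C)C
Why: O-Silylation of the phenol with imidazole as base; the bulky silyl ether is chosen to survive the basic and acidic steps up to step 10. No stereocentre is involved.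

Step 2
Reactants: 3 (R)-4-benzyl-1,3-oxazolidin-2-one; 4 methyl 4-chloro-4-oxobutanoate
Product: 5 methyl 4-[(4R)-4-benzyl-2-oxo-1,3-oxazolidin-3-yl]-4-oxobutanoate
Conditions: n-BuLi, THF, −78 °C; then 4, −78 to 0 °C
Reagents that add atoms: none
Why: N-Acylation of the lithiated oxazolidinone by the acid chloride; the methyl ester is far less electrophilic at −78 °C and the auxiliary centre is untouched.

Step 3
Reactants: 5 methyl 4-[(4R)-4-benzyl-2-oxo-1,3-oxazolidin-3-yl]-4-oxobutanoate; 2 3-methoxy-4-[(triisopropylsilyl)oxy]benzaldehyde
Product: 7 (4R)-4-benzyl-3-{[(2R,3R)-2-{3-methoxy-4-[(triisopropylsilyl)oxy]phenyl}-5-oxooxolan-3-yl]carbonyl}-1,3-oxazolidin-2-one (aryl trans to the acyl group), via syn-aldol adduct 6 (not isolated)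
Conditions: Bu2BOTf, i-Pr2NEt, CH2Cl2, −78 to 0 °C; pH 7 buffer/MeOH/H2O2, 0 °C; then pyridinium p-toluenesulfonate (cat.), toluene, 50 °C
Reagents that add atoms: none
Why: Evans syn aldol: Bu2BOTf and the amine enolise the imide (not the ester) to the Z boron enolate, which adds to 2 through a chair Zimmerman–Traxler transition state on the face away from the benzyl group of the (R)-auxiliary, setting C4 (the centre that survives into 21) and C4a as the syn pair. The carbinol then closes onto the methyl ester (lactonisation), and a syn adduct can only give the trans lactone.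

Step 4
Reactants: 7 (4R)-4-benzyl-3-{[(2R,3R)-2-{3-methoxy-4-[(triisopropylsilyl)oxy]phenyl}-5-oxooxolan-3-yl]carbonyl}-1,3-oxazolidin-2-one
Product: 9 (2R,3R)-2-{3-methoxy-4-[(triisopropylsilyl)oxy]phenyl}-5-oxooxolane-3-carboxylic acid (trans paraconic acid), via peroxy acid 8 (not isolated)
Conditions: LiOH, H2O2, THF–H2O, 0 °C; Na2SO3; 1 M HCl to pH 2
Reagents that add atoms: hydrogen peroxide, OO
Why: Hydroperoxide attacks the exocyclic imide carbonyl (LiOOH cleavage of an N-acyloxazolidinone), sulfite reduces the peroxy acid, and acidification recloses any lactone opened by hydroxide; 3 is recovered. The carboxyl-bearing carbon is already trans to the aryl group, its stable arrangement, so no epimerisation is expected.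

Step 5
Reactants: 9 (2R,3R)-2-{3-methoxy-4-[(triisopropylsilyl)oxy]phenyl}-5-oxooxolane-3-carboxylic acid
Product: 10 (4S,5R)-4-(hydroxymethyl)-5-{3-methoxy-4-[(triisopropylsilyl)oxy]phenyl}oxolan-2-one
Conditions: BH3·THF, THF, 0 °C to rt; MeOH
Reagents that add atoms: none
Why: Chemoselective borane reduction: a carboxylic acid is reduced through its acyloxyborane much faster than a lactone. The medium is never basic, so the product cannot translactonise and no stereocentre is touched.

Step 6
Reactants: 11 3,4,5-trimethoxybenzyl alcohol
Product: 12 3,4,5-trimethoxybenzyl 2,2,2-trichloroacetimidate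
Conditions: Cl3CCN, 1,8-diazabicyclo[5.4.0]undec-7-ene (cat.), CH2Cl2, 0 °C
Reagents that add atoms: trichloroacetonitrile, N#CC(Cl)(Cl)Cl
Why: Base-catalysed addition of the benzylic alkoxide to the nitrile (trichloroacetimidate formation); the reagent is used crude in step 7.

Step 7
Reactants: 10 (4S,5R)-4-(hydroxymethyl)-5-{3-methoxy-4-[(triisopropylsilyl)oxy]phenyl}oxolan-2-one; 12 3,4,5-trimethoxybenzyl 2,2,2-trichloroacetimidate
Product: 13 (4S,5R)-5-{3-methoxy-4-[(triisopropylsilyl)oxy]phenyl}-4-{[(3,4,5-trimethoxybenzyl)oxy]methyl}oxolan-2-one
Conditions: Me3SiOTf (5 mol%), 4 Å molecular sieves, CH2Cl2, −40 to −20 °C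
Reagents that add atoms: none
Why: Acid-catalysed O-benzylation with a trichloroacetimidate forms O1–C2 without ever generating the alkoxide of 10, which would translactonise. Catalytic acid at low temperature should leave the aryl silyl ether and the benzylic lactone C–O bond intact.

Step 8
Reactants: 13 (4S,5R)-5-{3-methoxy-4-[(triisopropylsilyl)oxy]phenyl}-4-{[(3,4,5-trimethoxybenzyl)oxy]methyl}oxolan-2-one
Product: 15 (4S,5R)-3-diazo-5-{3-methoxy-4-[(triisopropylsilyl)oxy]phenyl}-4-{[(3,4,5-trimethoxybenzyl)oxy]methyl}oxolan-2-one, via α-trifluoroacetyl lactone 14 (not isolated)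
Conditions: LiN(SiMe3)2, THF, −78 °C; CF3CO2CH2CF3; aq. HCl work-up; then 4-acetamidobenzenesulfonyl azide, Et3N, H2O (1 equiv), MeCN, rt
Reagents that add atoms: 4-acetamidobenzenesulfonyl azide, CC(=O)Nc1ccc(cc1)S(=O)(=O)N=[N+]=[N-] (the two diazo nitrogens); 2,2,2-trifluoroethyl trifluoroacetate, O=C(OCC(F)(F)F)C(F)(F)F (the trifluoroacetyl group of 14, lost again in 15)
Why: Claisen trifluoroacetylation of the lactone enolate activates C3, and Regitz-type diazo transfer with loss of the trifluoroacetyl group (deacylative diazo transfer) gives the α-diazo lactone. Only C3 is deprotonated and it carries no β-leaving group, so both lactone stereocentres are retained.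

Step 9
Reactants: 15 (4S,5R)-3-diazo-5-{3-methoxy-4-[(triisopropylsilyl)oxy]phenyl}-4-{[(3,4,5-trimethoxybenzyl)oxy]methyl}oxolan-2-one
Product: 16 (1R,2S,5S,6R)-6-{3-methoxy-4-[(triisopropylsilyl)oxy]phenyl}-2-(3,4,5-trimethoxyphenyl)-3,7-dioxabicyclo[3.3.0]octan-8-one (cis-fused; ring A endo and syn to the lactone carbonyl; ring B exo)
Conditions: Rh2(OAc)4 (2 mol%), CH2Cl2, rt, slow addition of 15
Reagents that add atoms: none
Why: Rh2(OAc)4 (divalent rhodium) expels N2 from 15 and gives an electrophilic rhodium carbene at C3, lying in the plane of the lactone with the ether tether of C4 beside it. One of the two C2–H bonds overlaps with the empty carbene orbital and, in a single asynchronous three-centre transition state, hydride passes to C3 while C2–C3 forms and the catalyst is released; the closest known reaction type is the dirhodium-catalysed intramolecular 1,5 C–H insertion of α-diazo-γ-butyrolactones into benzylic ether C–H bonds. The oxolane ring (O1, C2, C3, C4, C5) is closed by 1,5-insertion through a five-membered transition-state ring, the only size the three-atom tether C4–C5–O1 allows without strain. C3 is controlled by C4: the tether reaches the carbene only from the lactone face that carries C5, so the fusion is necessarily cis and C3a ends cis to C4a. C2 is controlled by the catalyst: the dirhodium core with its acetate wall sits on the exo side of the forming bicycle, so ring A is expected to turn to the endo side, syn to the lactone carbonyl, which is the kinetic arrangement and the opposite of what 21 needs; it is corrected in step 12, where any exo isomer converges as well. The step needs site selectivity for C2–H over 1,2-hydride shift from C4 (butenolide formation), over attack on the two electron-rich rings and over carbene dimerisation. It is secured by the double activation of C2–H (α to O1 and benzylic to ring A), by the ring-size preference, by the moderately electrophilic acetate ligands and by slow addition of 15.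

Step 10
Reactants: 16 (1R,2S,5S,6R)-6-{3-methoxy-4-[(triisopropylsilyl)oxy]phenyl}-2-(3,4,5-trimethoxyphenyl)-3,7-dioxabicyclo[3.3.0]octan-8-one
Product: 19 (2S,3R,4S)-4-(4-hydroxy-3-methoxybenzyl)-2-(3,4,5-trimethoxyphenyl)oxolane-3-carboxylic acid (all-cis), via free phenol lactone 17 (not isolated), via quinone methide acid 18 (not isolated)
Conditions: Bu4NF (1.2 equiv), NaBH4 (4 equiv), THF–i-PrOH, 0 °C to rt; 1 M HCl work-up
Reagents that add atoms: none
Why: Fluoride removes the silyl group, the para-phenoxide of ring B expels the lactone carboxylate by 1,6-elimination (the way fluoride-labile 4-silyloxybenzyl esters release acids), and borohydride adds to the exocyclic carbon C4a of the quinone methide (1,6-reduction), leaving C4a as CH2. Ring A has no free para oxygen, so C2–O1 cannot react in this way; C2, C3 and C4 are not involved.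

Step 11
Reactants: 19 (2S,3R,4S)-4-(4-hydroxy-3-methoxybenzyl)-2-(3,4,5-trimethoxyphenyl)oxolane-3-carboxylic acid
Product: 20 [(2S,3S,4S)-4-(4-hydroxy-3-methoxybenzyl)-2-(3,4,5-trimethoxyphenyl)oxolan-3-yl]methanol (all-cis; C2 epimer of the target)
Conditions: BH3·THF, THF, 0 °C to rt; MeOH
Reagents that add atoms: none
Why: Chemoselective borane reduction of the carboxylic acid to the primary alcohol C3a–OH; ethers and arenes are inert, the phenol is only borylated until the methanol quench, and no stereocentre is affected.

Step 12
Reactants: 20 [(2S,3S,4S)-4-(4-hydroxy-3-methoxybenzyl)-2-(3,4,5-trimethoxyphenyl)oxolan-3-yl]methanol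
Product: 21 [(2R,3S,4S)-4-(4-hydroxy-3-methoxybenzyl)-2-(3,4,5-trimethoxyphenyl)oxolan-3-yl]methanol (target; ring A trans to C3a, C3a cis to C4a)
Conditions: BF3·OEt2 (0.2 equiv), CH2Cl2, −30 to 0 °C, stopped at equilibrium; Et3N quench
Reagents that add atoms: none
Why: Acid-catalysed epimerisation of a 2-aryloxolane: reversible heterolysis of the benzylic C2–O1 bond gives the ring A-stabilised cation, and reclosure by the C5 hydroxyl under thermodynamic control should place ring A trans to C3a, relieving the all-cis strain; C3 and C4 take no part. Closure by oxygen is expected to be much faster per ionisation than Friedel–Crafts attack by ring B, so low temperature, sub-stoichiometric acid and an early quench should keep that irreversible channel small; unchanged 20 can be resubmitted.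

## Compound list

1 | vanillin (4-hydroxy-3-methoxybenzaldehyde) | COc1cc(C=O)ccc1O | starting material
2 | 3-methoxy-4-[(triisopropylsilyl)oxy]benzaldehyde | COc1cc(C=O)ccc1O[Si](C(C)C)(C(C)C)C(C)C | intermediate
3 | (R)-4-benzyl-1,3-oxazolidin-2-one | O=C1OC[C@@H](Cc2ccccc2)N1 | starting material
4 | methyl 4-chloro-4-oxobutanoate | COC(=O)CCC(Cl)=O | starting material
5 | methyl 4-[(4R)-4-benzyl-2-oxo-1,3-oxazolidin-3-yl]-4-oxobutanoate | COC(=O)CCC(=O)N1C(=O)OC[C@H]1Cc1ccccc1 | intermediate
6 | methyl (3R,4R)-3-{[(4R)-4-benzyl-2-oxo-1,3-oxazolidin-3-yl]carbonyl}-4-hydroxy-4-{3-methoxy-4-[(triisopropylsilyl)oxy]phenyl}butanoate (syn aldol adduct) | COC(=O)C[C@@H](C(=O)N1C(=O)OC[C@H]1Cc1ccccc1)[C@@H](O)c1ccc(O[Si](C(C)C)(C(C)C)C(C)C)c(OC)c1 | intermediate (not isolated)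
7 | (4R)-4-benzyl-3-{[(2R,3R)-2-{3-methoxy-4-[(triisopropylsilyl)oxy]phenyl}-5-oxooxolan-3-yl]carbonyl}-1,3-oxazolidin-2-one | O=C1C[C@@H](C(=O)N2C(=O)OC[C@H]2Cc2ccccc2)[C@H](c2ccc(O[Si](C(C)C)(C(C)C)C(C)C)c(OC)c2)O1 | intermediate
8 | (2R,3R)-2-{3-methoxy-4-[(triisopropylsilyl)oxy]phenyl}-5-oxooxolane-3-carboperoxoic acid (present as its lithium salt) | O=C1C[C@@H](C(=O)OO)[C@H](c2ccc(O[Si](C(C)C)(C(C)C)C(C)C)c(OC)c2)O1 | intermediate (not isolated)
9 | (2R,3R)-2-{3-methoxy-4-[(triisopropylsilyl)oxy]phenyl}-5-oxooxolane-3-carboxylic acid | O=C1C[C@@H](C(O)=O)[C@H](c2ccc(O[Si](C(C)C)(C(C)C)C(C)C)c(OC)c2)O1 | intermediate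
10 | (4S,5R)-4-(hydroxymethyl)-5-{3-methoxy-4-[(triisopropylsilyl)oxy]phenyl}oxolan-2-one | O=C1C[C@@H](CO)[C@H](c2ccc(O[Si](C(C)C)(C(C)C)C(C)C)c(OC)c2)O1 | intermediate
11 | 3,4,5-trimethoxybenzyl alcohol | COc1cc(CO)cc(OC)c1OC | starting material
12 | 3,4,5-trimethoxybenzyl 2,2,2-trichloroacetimidate | COc1cc(COC(=N)C(Cl)(Cl)Cl)cc(OC)c1OC | intermediate
13 | (4S,5R)-5-{3-methoxy-4-[(triisopropylsilyl)oxy]phenyl}-4-{[(3,4,5-trimethoxybenzyl)oxy]methyl}oxolan-2-one | O=C1C[C@@H](COCc2cc(OC)c(OC)c(OC)c2)[C@H](c2ccc(O[Si](C(C)C)(C(C)C)C(C)C)c(OC)c2)O1 | intermediate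
14 | (4S,5R)-5-{3-methoxy-4-[(triisopropylsilyl)oxy]phenyl}-3-(trifluoroacetyl)-4-{[(3,4,5-trimethoxybenzyl)oxy]methyl}oxolan-2-one (C3 epimers and enol form) | O=C1C(C(=O)C(F)(F)F)[C@@H](COCc2cc(OC)c(OC)c(OC)c2)[C@H](c2ccc(O[Si](C(C)C)(C(C)C)C(C)C)c(OC)c2)O1 | intermediate (not isolated)
15 | (4S,5R)-3-diazo-5-{3-methoxy-4-[(triisopropylsilyl)oxy]phenyl}-4-{[(3,4,5-trimethoxybenzyl)oxy]methyl}oxolan-2-one | O=C1O[C@@H](c2ccc(O[Si](C(C)C)(C(C)C)C(C)C)c(OC)c2)[C@H](COCc2cc(OC)c(OC)c(OC)c2)C1=[N+]=[N-] | intermediate
16 | (1R,2S,5S,6R)-6-{3-methoxy-4-[(triisopropylsilyl)oxy]phenyl}-2-(3,4,5-trimethoxyphenyl)-3,7-dioxabicyclo[3.3.0]octan-8-one (2-endo, 6-exo) | O=C1O[C@@H](c2ccc(O[Si](C(C)C)(C(C)C)C(C)C)c(OC)c2)[C@@H]2CO[C@H](c3cc(OC)c(OC)c(OC)c3)[C@H]12 | intermediate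
17 | (1R,2S,5S,6R)-6-(4-hydroxy-3-methoxyphenyl)-2-(3,4,5-trimethoxyphenyl)-3,7-dioxabicyclo[3.3.0]octan-8-one (present as its phenoxide) | O=C1O[C@@H](c2ccc(O)c(OC)c2)[C@@H]2CO[C@H](c3cc(OC)c(OC)c(OC)c3)[C@H]12 | intermediate (not isolated)
18 | (2S,3R,4S)-4-[(3-methoxy-4-oxocyclohexa-2,5-dien-1-ylidene)methyl]-2-(3,4,5-trimethoxyphenyl)oxolane-3-carboxylic acid (present as its carboxylate; alkene geometry not defined) | COC1=CC(=C[C@@H]2CO[C@H](c3cc(OC)c(OC)c(OC)c3)[C@@H]2C(O)=O)C=CC1=O | intermediate (not isolated)
19 | (2S,3R,4S)-4-(4-hydroxy-3-methoxybenzyl)-2-(3,4,5-trimethoxyphenyl)oxolane-3-carboxylic acid | COc1cc(C[C@@H]2CO[C@H](c3cc(OC)c(OC)c(OC)c3)[C@@H]2C(O)=O)ccc1O | intermediate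
20 | [(2S,3S,4S)-4-(4-hydroxy-3-methoxybenzyl)-2-(3,4,5-trimethoxyphenyl)oxolan-3-yl]methanol | COc1cc(C[C@@H]2CO[C@H](c3cc(OC)c(OC)c(OC)c3)[C@@H]2CO)ccc1O | intermediate
21 | [(2R,3S,4S)-4-(4-hydroxy-3-methoxybenzyl)-2-(3,4,5-trimethoxyphenyl)oxolan-3-yl]methanol | COc1cc(C[C@@H]2CO[C@@H](c3cc(OC)c(OC)c(OC)c3)[C@@H]2CO)ccc1O | target

## Step count and least certain steps

Total step count: 12. Longest linear sequence: 10 steps (steps 1, 3, 4, 5, 7, 8, 9, 10, 11, 12; 1 → 2 → 7 → 9 → 10 → 13 → 15 → 16 → 19 → 20 → 21).

Step 9 (key step). The most likely failure is diversion of the carbene before it reaches C2–H: 1,2-hydride migration from the neighbouring tertiary C4–H, electrophilic attack on one of the electron-rich arenes, or carbene dimerisation if the diazo compound accumulates. The sense at C2 is not a hazard, because either epimer reaches the same equilibrium in step 12. The fallback sets out from 10 and returns at 16. Acylation of the primary hydroxyl with purchased 3,4,5-trimethoxybenzoyl chloride (Et3N, 4-(dimethylamino)pyridine, CH2Cl2) would give [(2R,3S)-2-{3-methoxy-4-[(triisopropylsilyl)oxy]phenyl}-5-oxooxolan-3-yl]methyl 3,4,5-trimethoxybenzoate F1. LiN(SiMe3)2 (2 equiv, THF, −78 to 0 °C) would form the lactone enolate, whose C3 attacks the tethered aryl ester carbonyl (intramolecular Claisen condensation of the Dieckmann type, five-membered and necessarily cis-fused). This makes C2–C3 at the ketone level and, after work-up, the bicyclic hemiketal (1R,5S,6R)-2-hydroxy-6-{3-methoxy-4-[(triisopropylsilyl)oxy]phenyl}-2-(3,4,5-trimethoxyphenyl)-3,7-dioxabicyclo[3.3.0]octan-8-one F2. Ionic reduction (Et3SiH, BF3·OEt2, CH2Cl2, −78 °C) through the C2 oxocarbenium ion, with hydride entering on the convex face, would give 16.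

Step 12. The most likely failure is irreversible intramolecular Friedel–Crafts alkylation: once the reversible oxygen closure has been passed many times, the C2 cation is captured by ring B at the position para to its methoxy group, closing a six-membered carbocycle. Equilibration may also stall if the acid is tied up by the hydroxyl groups. The fallback sets out from 20 and returns at 21, and avoids the cation altogether. Acetylation (Ac2O, pyridine) would give [(2S,3S,4S)-4-(4-acetoxy-3-methoxybenzyl)-2-(3,4,5-trimethoxyphenyl)oxolan-3-yl]methyl acetate F3. Thiol-catalysed radical-chain epimerisation (tert-dodecanethiol cat., azobisisobutyronitrile, chlorobenzene, 80 °C) would abstract and return the weak benzylic, α-oxygenated C2–H reversibly through a planar radical, leading to the more stable [(2R,3S,4S)-4-(4-acetoxy-3-methoxybenzyl)-2-(3,4,5-trimethoxyphenyl)oxolan-3-yl]methyl acetate F4. K2CO3 in MeOH would then remove both acetates to give 21.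

Step 10. The most likely failure is tautomerisation of the quinone methide to a 4-vinylphenol through loss of the C4 proton, which would erase C4, if hydride delivery is slow. Premature borohydride reduction of the lactone carbonyl is the other risk, since no carboxylate could then leave. The fallback sets out from 16 and returns at 19. Hydrogenolysis of the benzylic lactone C–O bond (H2, palladium on carbon (Pd/C), EtOAc, rt; an acyloxy group leaves more readily than the ether oxygen at C2) would give (2S,3R,4S)-4-{3-methoxy-4-[(triisopropylsilyl)oxy]benzyl}-2-(3,4,5-trimethoxyphenyl)oxolane-3-carboxylic acid F5, and Bu4NF in THF would then free the phenol to give 19.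

Step 7. The most likely failure is acid-triggered ionisation of the benzylic lactone C–O bond, or self-condensation or rearrangement of the electron-rich imidate before the alcohol intercepts it. The fallback sets out from 10 and returns at 13: neutral silver-assisted alkylation with purchased 3,4,5-trimethoxybenzyl bromide (Ag2O, CH2Cl2, rt, in the dark) forms the same ether bond from the opposite polarity of activation. It makes no compound outside the list (F0).

## Further compounds

F1 | step 9 | [(2R,3S)-2-{3-methoxy-4-[(triisopropylsilyl)oxy]phenyl}-5-oxooxolan-3-yl]methyl 3,4,5-trimethoxybenzoate | O=C1C[C@@H](COC(=O)c2cc(OC)c(OC)c(OC)c2)[C@H](c2ccc(O[Si](C(C)C)(C(C)C)C(C)C)c(OC)c2)O1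
F2 | step 9 | (1R,5S,6R)-2-hydroxy-6-{3-methoxy-4-[(triisopropylsilyl)oxy]phenyl}-2-(3,4,5-trimethoxyphenyl)-3,7-dioxabicyclo[3.3.0]octan-8-one (both C2 anomers) | O=C1O[C@@H](c2ccc(O[Si](C(C)C)(C(C)C)C(C)C)c(OC)c2)[C@@H]2COC(O)(c3cc(OC)c(OC)c(OC)c3)[C@H]12
F3 | step 12 | [(2S,3S,4S)-4-(4-acetoxy-3-methoxybenzyl)-2-(3,4,5-trimethoxyphenyl)oxolan-3-yl]methyl acetate | COc1cc(C[C@@H]2CO[C@H](c3cc(OC)c(OC)c(OC)c3)[C@@H]2COC(C)=O)ccc1OC(C)=O
F4 | step 12 | [(2R,3S,4S)-4-(4-acetoxy-3-methoxybenzyl)-2-(3,4,5-trimethoxyphenyl)oxolan-3-yl]methyl acetate | COc1cc(C[C@@H]2CO[C@@H](c3cc(OC)c(OC)c(OC)c3)[C@@H]2COC(C)=O)ccc1OC(C)=O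
F5 | step 10 | (2S,3R,4S)-4-{3-methoxy-4-[(triisopropylsilyl)oxy]benzyl}-2-(3,4,5-trimethoxyphenyl)oxolane-3-carboxylic acid | COc1cc(C[C@@H]2CO[C@H](c3cc(OC)c(OC)c(OC)c3)[C@@H]2C(O)=O)ccc1O[Si](C(C)C)(C(C)C)C(C)C
F0 | step 7 | none | none
A1 | alternative 1 | diethyl (Z)-4-[4-(benzyloxy)-3-methoxybenzylidene]-2-(3,4,5-trimethoxyphenyl)oxolane-3,3-dicarboxylate (drawn with C2 as in 21; the step itself gives both enantiomers) | COc1cc(/C=C2\CO[C@@H](c3cc(OC)c(OC)c(OC)c3)C2(C(=O)OCC)C(=O)OCC)ccc1OCc1ccccc1
A2 | alternative 1 | diethyl 2-(3,4,5-trimethoxybenzylidene)propanedioate | CCOC(=O)C(=Cc1cc(OC)c(OC)c(OC)c1)C(=O)OCC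
A3 | alternative 1 | 1-(benzyloxy)-4-iodo-2-methoxybenzene | COc1cc(I)ccc1OCc1ccccc1
A4 | alternative 1 | prop-2-yn-1-ol | C#CCO
A5 | alternative 2 | tert-butyl{[4-{[4-(benzyloxy)-3-methoxyphenyl]bromomethylidene}-2-(3,4,5-trimethoxyphenyl)oxolan-3-yl]methoxy}diphenylsilane (2,3-trans; C2 and C3 as in 21) | COc1cc(/C(Br)=C2\CO[C@@H](c3cc(OC)c(OC)c(OC)c3)[C@@H]2CO[Si](c4ccccc4)(c5ccccc5)C(C)(C)C)ccc1OCc6ccccc6
A6 | alternative 2 | tert-butyl{[2-{[4-(benzyloxy)-3-methoxyphenyl]ethynyl}-3-(methoxymethoxy)-3-(3,4,5-trimethoxyphenyl)propyl]oxy}diphenylsilane (both centres as C2 and C3 of 21) | COCO[C@@H](c1cc(OC)c(OC)c(OC)c1)[C@@H](C#Cc1ccc(OCc2ccccc2)c(OC)c1)CO[Si](c1ccccc1)(c1ccccc1)C(C)(C)C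
A7 | alternative 3 | tert-butyl{[4-{4-[(tert-butyldimethylsilyl)oxy]-3-methoxybenzyl}-2-(3,4,5-trimethoxyphenyl)-2,3-dihydrofuran-3-yl]methoxy}dimethylsilane (2,3-trans; C2 and C3 as in 21) | COc1cc(CC2=CO[C@@H](c3cc(OC)c(OC)c(OC)c3)[C@@H]2CO[Si](C)(C)C(C)(C)C)ccc1O[Si](C)(C)C(C)(C)C
A8 | alternative 3 | 1-{4-[(tert-butyldimethylsilyl)oxy]-3-methoxybenzyl}-3-{[(tert-butyldimethylsilyl)oxy]methyl}-2-(3,4,5-trimethoxyphenyl)cyclopropane-1-carbaldehyde (the silyloxymethyl-bearing carbon configured as C3 of 21; the other two ring centres need not be single) | O=CC1(Cc2ccc(O[Si](C)(C)C(C)(C)C)c(OC)c2)C(c2cc(OC)c(OC)c(OC)c2)[C@@H]1CO[Si](C)(C)C(C)(C)C
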